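**Retrosynthetic overview**

1. The target 20 has one ring, a 6,7-dihydro-5H-oxepin-2-one (O1, C2=O, C3=C4, C5H2, C6H2, C7; C1′ is the carbinol carbon on C7). The last step removes two silyl ethers from lactone 19.
2. Key disconnection: C4–C5 and O1–C7 are cut together, a formal (4+3) annulation. The four-atom piece O=C2–C3=C4–OTf is the (Z)-enol triflate 16 and the three-carbon piece C5=C6–C7 is the vinyl oxirane 10. Forward, this is hydroboration, B-alkyl Suzuki–Miyaura coupling and opening of the oxirane by the ester oxygen in one flask.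
3. Enabling feature: the quaternary ring carbon C7 (bearing O1 and CH3) is bonded to the exocyclic carbinol carbon C1′. The O1–C7–C1′–OH array can therefore be stored as a temporary oxirane C7–O–C1′ (absent from the target) that is opened with inversion at C7. The ring C3=C4 bond holds C2(=O) cis to C5, and C7 carries no hydrogen, so the C5=C6 vinyl group has no allylic hydrogens.
4. 10 comes from nerol (1): silylation, cleavage of the distal alkene, Still–Gennari olefination, reduction, Sharpless epoxidation (sets both stereocentres), oxidation, methylenation. 16 comes from tert-butyl 5-oxopentanoate (11): Still–Gennari olefination, reduction, silylation, formylation, (Z)-enol triflation.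
5. Ring order: the temporary oxirane is made first (step 5); the oxepinone is closed in step 13 as the oxirane is opened.

Key step: step 13

Remark: TBDPS = tert-butyldiphenylsilyl. Assumption: phosphonate 5 and aldehyde 11 are taken as catalogue compounds.

**Route**

Step 1
Reactants: 1 nerol, (2Z)-3,7-dimethylocta-2,6-dien-1-ol
Product: 2 tert-butyl{[(2Z)-3,7-dimethylocta-2,6-dien-1-yl]oxy}diphenylsilane
Conditions: TBDPSCl, imidazole, DMF, 0 °C → rt
Reagents that add atoms: tert-butyl(chloro)diphenylsilane (TBDPSCl), CC(C)(C)[Si](Cl)(c1ccccc1)c1ccccc1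
Why: Imidazole-mediated silyl ether formation at the primary allylic alcohol should give an ether that survives the hydride, base and acid steps that follow.

Step 2
Reactants: 2 tert-butyl{[(2Z)-3,7-dimethylocta-2,6-dien-1-yl]oxy}diphenylsilane
Product: 4 (4Z)-6-(TBDPS-oxy)-4-methylhex-4-enal, via racemic epoxide 3 (not isolated)
Conditions: mCPBA (1.0 equiv), CH2Cl2, −20 → 0 °C; then H5IO6, THF/H2O, 0 °C
Reagents that add atoms: 3-chloroperoxybenzoic acid (mCPBA), OOC(=O)c1cccc(Cl)c1
Why: Prilezhaev epoxidation should occur at the more electron-rich distal alkene (the other is deactivated by the allylic oxygen and shielded by the silyl group), and periodic acid then cleaves the oxirane through its diol (glycol cleavage) to the aldehyde and acetone, destroying the stereocentre of 3.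

Step 3
Reactants: 4 (4Z)-6-(TBDPS-oxy)-4-methylhex-4-enal; 5 ethyl 2-[bis(2,2,2-trifluoroethoxy)phosphoryl]propanoate
Product: 6 ethyl (2Z,6Z)-8-(TBDPS-oxy)-2,6-dimethylocta-2,6-dienoate
Conditions: KN(SiMe3)2, 18-crown-6, THF, −78 °C
Reagents that add atoms: none
Why: In the Still–Gennari olefination the electron-poor phosphonate eliminates rapidly from the kinetic adduct under dissociating conditions, which should give the (Z)-trisubstituted enoate with the ester cis to the chain.

Step 4
Reactants: 6 ethyl (2Z,6Z)-8-(TBDPS-oxy)-2,6-dimethylocta-2,6-dienoate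
Product: 7 (2Z,6Z)-8-(TBDPS-oxy)-2,6-dimethylocta-2,6-dien-1-ol
Conditions: i-Bu2AlH (2.2 equiv), CH2Cl2, −78 °C
Reagents that add atoms: none
Why: 1,2-Reduction of the conjugated ester by the aluminium hydride should give the allylic alcohol without touching the alkene geometry or the silyl ether.

Step 5
Reactants: 7 (2Z,6Z)-8-(TBDPS-oxy)-2,6-dimethylocta-2,6-dien-1-ol
Product: 8 [(2S,3R)-2-methyl-3-[(3Z)-5-(TBDPS-oxy)-3-methylpent-3-en-1-yl]oxiran-2-yl]methanol
Conditions: Ti(OiPr)4 (cat.), L-(+)-diethyl tartrate (cat.), t-BuOOH, 4 Å molecular sieves, CH2Cl2, −20 °C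
Reagents that add atoms: tert-butyl hydroperoxide, CC(C)(C)OO
Why: In the Sharpless asymmetric epoxidation only the alkene bearing the free allylic hydroxyl is epoxidised; L-(+)-tartrate should deliver oxygen to the same face as in the conversion of nerol into (2S,3R)-2,3-epoxynerol, and the (Z)-alkene fixes the two chains cis on the oxirane, so both stereocentres are set here.

Step 6
Reactants: 8 [(2S,3R)-2-methyl-3-[(3Z)-5-(TBDPS-oxy)-3-methylpent-3-en-1-yl]oxiran-2-yl]methanol
Product: 9 (2R,3R)-2-methyl-3-[(3Z)-5-(TBDPS-oxy)-3-methylpent-3-en-1-yl]oxirane-2-carbaldehyde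
Conditions: Pr4N[RuO4] (cat.), N-methylmorpholine N-oxide, 4 Å molecular sieves, CH2Cl2, rt
Reagents that add atoms: none
Why: The Ley–Griffith oxidation is neutral and should leave the oxirane intact; the carbon next to the new aldehyde is quaternary, so it cannot epimerise (the descriptor changes only through priorities).

Step 7
Reactants: 9 (2R,3R)-2-methyl-3-[(3Z)-5-(TBDPS-oxy)-3-methylpent-3-en-1-yl]oxirane-2-carbaldehyde
Product: 10 (2S,3R)-2-ethenyl-2-methyl-3-[(3Z)-5-(TBDPS-oxy)-3-methylpent-3-en-1-yl]oxirane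
Conditions: Ph3PCH3Br, KN(SiMe3)2, THF, 0 °C; then 9, −78 → 0 °C
Reagents that add atoms: methyltriphenylphosphonium bromide, C[P+](c1ccccc1)(c1ccccc1)c1ccccc1.[Br-]
Why: Wittig methylenation of the non-enolisable epoxy aldehyde with the salt-free ylide should give the vinyl oxirane without affecting either stereocentre.

Step 8
Reactants: 11 tert-butyl 5-oxopentanoate; 5 ethyl 2-[bis(2,2,2-trifluoroethoxy)phosphoryl]propanoate
Product: 12 7-tert-butyl 1-ethyl (2Z)-2-methylhept-2-enedioate
Conditions: KN(SiMe3)2, 18-crown-6, THF, −78 °C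
Reagents that add atoms: none
Why: The Still–Gennari olefination should again give the (Z)-enoate, which places the future hydroxymethyl group cis to the chain as the target requires.

Step 9
Reactants: 12 7-tert-butyl 1-ethyl (2Z)-2-methylhept-2-enedioate
Product: 13 tert-butyl (5Z)-7-hydroxy-6-methylhept-5-enoate
Conditions: i-Bu2AlH (2.1 equiv), CH2Cl2, −78 °C
Reagents that add atoms: none
Why: Chemoselective aluminium hydride reduction: the conjugated ethyl ester should be reduced to the allylic alcohol at −78 °C while the hindered tert-butyl ester is not attacked at this temperature.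

Step 10
Reactants: 13 tert-butyl (5Z)-7-hydroxy-6-methylhept-5-enoate
Product: 14 tert-butyl (5Z)-7-(TBDPS-oxy)-6-methylhept-5-enoate
Conditions: TBDPSCl, imidazole, CH2Cl2, rt
Reagents that add atoms: tert-butyl(chloro)diphenylsilane (TBDPSCl), CC(C)(C)[Si](Cl)(c1ccccc1)c1ccccc1
Why: Silyl ether formation protects the allylic alcohol against the strong bases of the next two steps.

Step 11
Reactants: 14 tert-butyl (5Z)-7-(TBDPS-oxy)-6-methylhept-5-enoate
Product: 15 tert-butyl (5Z)-2-formyl-7-(TBDPS-oxy)-6-methylhept-5-enoate (racemic, aldehyde/enol mixture)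
Conditions: LiN(iPr)2, THF, −78 °C; then HCO2Et, −78 → 0 °C
Reagents that add atoms: ethyl formate, CCOC=O
Why: Crossed Claisen condensation of the lithium ester enolate with the non-enolisable formate should be driven by deprotonation of the α-formyl ester; the new centre is racemic and becomes sp2 in the next step.

Step 12
Reactants: 15 tert-butyl (5Z)-2-formyl-7-(TBDPS-oxy)-6-methylhept-5-enoate
Product: 16 tert-butyl (2Z,5Z)-7-(TBDPS-oxy)-6-methyl-2-({[(trifluoromethyl)sulfonyl]oxy}methylidene)hept-5-enoate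
Conditions: LiN(SiMe3)2, THF, −78 °C; then PhN(SO2CF3)2, −78 → 0 °C
Reagents that add atoms: N-phenylbis(trifluoromethanesulfonimide), O=S(=O)(N(c1ccccc1)S(=O)(=O)C(F)(F)F)C(F)(F)F
Why: Chelation-controlled enol triflation: lithium bridges the enolate and ester oxygens, so O-sulfonylation of this chelate should give the enol triflate with OTf cis to the ester, the geometry needed for the later ring closure.

Step 13
Reactants: 10 (2S,3R)-2-ethenyl-2-methyl-3-[(3Z)-5-(TBDPS-oxy)-3-methylpent-3-en-1-yl]oxirane; 16 tert-butyl (2Z,5Z)-7-(TBDPS-oxy)-6-methyl-2-({[(trifluoromethyl)sulfonyl]oxy}methylidene)hept-5-enoate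
Product: 19 (7R)-7-[(1R,4Z)-6-(TBDPS-oxy)-1-hydroxy-4-methylhex-4-en-1-yl]-3-[(3Z)-5-(TBDPS-oxy)-4-methylpent-3-en-1-yl]-7-methyl-6,7-dihydro-5H-oxepin-2-one, via alkylborane 17 (not isolated), via epoxy ester 18 (not isolated)
Conditions: 9-BBN dimer, THF, 0 °C → rt; then 16, PdCl2(dppf) (cat.), K3PO4 (3 M aq.), THF, rt; then evaporation, CH2Cl2, CF3CO2H, 0 °C (one flask, no isolation)
Reagents that add atoms: 9-borabicyclo[3.3.1]nonane (9-BBN; its boron bicycle is carried only by intermediate 17, product 19 keeps only its hydrogen), B1C2CCCC1CCC2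
Why: 9-BBN should add only across the monosubstituted C5=C6 bond of 10 (C7 is quaternary, so there are no allylic hydrogens, and the trisubstituted alkenes react far more slowly) to give the primary alkylborane 17; zerovalent palladium then inserts into the C–OTf bond of 16 with retention, the alkyl group passes from boron to palladium and reductive elimination joins C4 to C5, a B-alkyl Suzuki–Miyaura coupling of an enol triflate. In 18 the retained (Z)-geometry holds the tert-butyl ester cis to the new chain, so that on acidification its carbonyl oxygen should attack the protonated oxirane at the tertiary carbon in a 7-exo-tet closure, and the dioxacarbenium ion then loses 2-methylpropene; this ester participation is known for epoxy tert-butyl esters and carbonates in smaller rings. C7 is set by inversion at the oxirane carbon and C1′ keeps the configuration from step 5, so the single Sharpless epoxidation controls both stereocentres of the target. The step needs chemoselective hydroboration (secured by the substitution pattern), retention of the enol geometry through the coupling (stereospecific oxidative addition) and attack at the tertiary rather than the secondary oxirane carbon (favoured by cation stabilisation and by a 7- over an 8-membered ring).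

Step 14
Reactants: 19 (7R)-7-[(1R,4Z)-6-(TBDPS-oxy)-1-hydroxy-4-methylhex-4-en-1-yl]-3-[(3Z)-5-(TBDPS-oxy)-4-methylpent-3-en-1-yl]-7-methyl-6,7-dihydro-5H-oxepin-2-one
Product: 20 CNP0139192.1, (7R)-7-[(1R,4Z)-1,6-dihydroxy-4-methylhex-4-en-1-yl]-3-[(3Z)-5-hydroxy-4-methylpent-3-en-1-yl]-7-methyl-6,7-dihydro-5H-oxepin-2-one
Conditions: Bu4NF, AcOH (1:1), THF, 0 °C → rt
Reagents that add atoms: none
Why: Fluoride-mediated desilylation buffered with acetic acid should free both primary allylic alcohols without opening or isomerising the unsaturated lactone.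

**Compound list**

1 | nerol, (2Z)-3,7-dimethylocta-2,6-dien-1-ol | CC(C)=CCC/C(C)=C\CO | starting material
2 | tert-butyl{[(2Z)-3,7-dimethylocta-2,6-dien-1-yl]oxy}diphenylsilane | CC(C)=CCC/C(C)=C\CO[Si](c1ccccc1)(c1ccccc1)C(C)(C)C | intermediate
3 | tert-butyl{[(2Z)-5-(3,3-dimethyloxiran-2-yl)-3-methylpent-2-en-1-yl]oxy}diphenylsilane (racemic) | CC1(C)OC1CC/C(C)=C\CO[Si](c2ccccc2)(c2ccccc2)C(C)(C)C | intermediate (not isolated)
4 | (4Z)-6-(TBDPS-oxy)-4-methylhex-4-enal | O=CCC/C(C)=C\CO[Si](c1ccccc1)(c1ccccc1)C(C)(C)C | intermediate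
5 | ethyl 2-[bis(2,2,2-trifluoroethoxy)phosphoryl]propanoate (racemic) | CCOC(=O)C(C)P(=O)(OCC(F)(F)F)OCC(F)(F)F | starting material
6 | ethyl (2Z,6Z)-8-(TBDPS-oxy)-2,6-dimethylocta-2,6-dienoate | CCOC(=O)/C(C)=C\CC/C(C)=C\CO[Si](c1ccccc1)(c1ccccc1)C(C)(C)C | intermediate
7 | (2Z,6Z)-8-(TBDPS-oxy)-2,6-dimethylocta-2,6-dien-1-ol | OC/C(C)=C\CC/C(C)=C\CO[Si](c1ccccc1)(c1ccccc1)C(C)(C)C | intermediate
8 | [(2S,3R)-2-methyl-3-[(3Z)-5-(TBDPS-oxy)-3-methylpent-3-en-1-yl]oxiran-2-yl]methanol | OC[C@@]1(C)[C@@H](CC/C(C)=C\CO[Si](c2ccccc2)(c2ccccc2)C(C)(C)C)O1 | intermediate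
9 | (2R,3R)-2-methyl-3-[(3Z)-5-(TBDPS-oxy)-3-methylpent-3-en-1-yl]oxirane-2-carbaldehyde | O=C[C@@]1(C)[C@@H](CC/C(C)=C\CO[Si](c2ccccc2)(c2ccccc2)C(C)(C)C)O1 | intermediate
10 | (2S,3R)-2-ethenyl-2-methyl-3-[(3Z)-5-(TBDPS-oxy)-3-methylpent-3-en-1-yl]oxirane | C=C[C@@]1(C)[C@@H](CC/C(C)=C\CO[Si](c2ccccc2)(c2ccccc2)C(C)(C)C)O1 | intermediate
11 | tert-butyl 5-oxopentanoate | CC(C)(C)OC(=O)CCCC=O | starting material
12 | 7-tert-butyl 1-ethyl (2Z)-2-methylhept-2-enedioate | CCOC(=O)/C(C)=C\CCCC(=O)OC(C)(C)C | intermediate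
13 | tert-butyl (5Z)-7-hydroxy-6-methylhept-5-enoate | OC/C(C)=C\CCCC(=O)OC(C)(C)C | intermediate
14 | tert-butyl (5Z)-7-(TBDPS-oxy)-6-methylhept-5-enoate | C/C(=C/CCCC(=O)OC(C)(C)C)CO[Si](c1ccccc1)(c1ccccc1)C(C)(C)C | intermediate
15 | tert-butyl (5Z)-2-formyl-7-(TBDPS-oxy)-6-methylhept-5-enoate (racemic) | C/C(=C/CCC(C=O)C(=O)OC(C)(C)C)CO[Si](c1ccccc1)(c1ccccc1)C(C)(C)C | intermediate
16 | tert-butyl (2Z,5Z)-7-(TBDPS-oxy)-6-methyl-2-({[(trifluoromethyl)sulfonyl]oxy}methylidene)hept-5-enoate | C/C(=C/CC/C(=C/OS(=O)(=O)C(F)(F)F)C(=O)OC(C)(C)C)CO[Si](c1ccccc1)(c1ccccc1)C(C)(C)C | intermediate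
17 | 9-{2-[(2S,3R)-2-methyl-3-[(3Z)-5-(TBDPS-oxy)-3-methylpent-3-en-1-yl]oxiran-2-yl]ethyl}-9-borabicyclo[3.3.1]nonane | B1(C2CCCC1CCC2)CC[C@@]3(C)[C@@H](CC/C(C)=C\CO[Si](c4ccccc4)(c4ccccc4)C(C)(C)C)O3 | intermediate (not isolated)
18 | tert-butyl (2Z)-2-[(3Z)-5-(TBDPS-oxy)-4-methylpent-3-en-1-yl]-5-[(2S,3R)-2-methyl-3-[(3Z)-5-(TBDPS-oxy)-3-methylpent-3-en-1-yl]oxiran-2-yl]pent-2-enoate | C/C(=C/CC/C(=C/CC[C@@]1(C)[C@@H](CC/C(C)=C\CO[Si](c2ccccc2)(c2ccccc2)C(C)(C)C)O1)C(=O)OC(C)(C)C)CO[Si](c1ccccc1)(c1ccccc1)C(C)(C)C | intermediate (not isolated)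
19 | (7R)-7-[(1R,4Z)-6-(TBDPS-oxy)-1-hydroxy-4-methylhex-4-en-1-yl]-3-[(3Z)-5-(TBDPS-oxy)-4-methylpent-3-en-1-yl]-7-methyl-6,7-dihydro-5H-oxepin-2-one | C/C(=C/CCC1=CCC[C@](C)([C@H](O)CC/C(C)=C\CO[Si](c2ccccc2)(c2ccccc2)C(C)(C)C)OC1=O)CO[Si](c1ccccc1)(c1ccccc1)C(C)(C)C | intermediate
20 | CNP0139192.1, (7R)-7-[(1R,4Z)-1,6-dihydroxy-4-methylhex-4-en-1-yl]-3-[(3Z)-5-hydroxy-4-methylpent-3-en-1-yl]-7-methyl-6,7-dihydro-5H-oxepin-2-one | C/C(=C/CCC1=CCC[C@](C)([C@H](O)CC/C(C)=C\CO)OC1=O)CO | target

**Step count and risks**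

Total step count: 14. Longest linear sequence: 9 steps (steps 1–7, 13, 14, from nerol).

Steps most likely to fail:

Step 13. The B–H bond may deliver hydride to the vinyl terminus with opening of the adjacent oxirane instead of adding across the double bond, or the boron may activate the oxirane before the alkyl group reaches palladium. The fallback replaces the two-electron boron route by a one-electron coupling from a silicate; it sets out from 10 (with 16) and comes back at 18. Hydrosilylation of 10 with HSi(OMe)3 and Pt2[(CH2=CHMe2Si)2O]3 (cat.) should give the terminal trimethoxysilane, trimethoxy{2-[(2S,3R)-2-methyl-3-[(3Z)-5-(TBDPS-oxy)-3-methylpent-3-en-1-yl]oxiran-2-yl]ethyl}silane F1. Catechol and Et3N convert it into the triethylammonium bis(catecholato)silicate F2. Under blue light with Ru(bpy)3(PF6)2, NiCl2(dme) and 4,4′-di-tert-butyl-2,2′-bipyridine in DMF, F2 should be oxidised to the primary alkyl radical, which nickel couples with 16 with retention of the alkene geometry to give 18. Treatment of 18 with CF3CO2H as in step 13 then gives 19.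

Step 12. Sulfonylation may run through the open enolate instead of the lithium chelate and erode the (Z)-geometry, and only the (Z)-isomer can close the ring. The fallback builds the ring C3=C4 bond by a Z-selective Horner–Wadsworth–Emmons olefination instead; it sets out from 8 and 14 and comes back at 18. Alcohol 8 with Tf2O and 2,6-lutidine at −78 °C should give the epoxy triflate F3. Displacement with LiCH2CN gives 3-[(2S,3R)-2-methyl-3-[(3Z)-5-(TBDPS-oxy)-3-methylpent-3-en-1-yl]oxiran-2-yl]propanenitrile F4. i-Bu2AlH at −78 °C followed by mild hydrolysis gives the corresponding propanal F5. Ester 14 with LiN(iPr)2 (2 equiv) and (PhO)2P(O)Cl gives, after phosphorus migration from oxygen to carbon, the α-(diphenoxyphosphoryl) ester F6. Deprotonation of F6 with NaH and addition of F5 at −78 → 0 °C should give the (Z)-enoate 18, which is taken to 19 with CF3CO2H as in step 13.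

Step 5. Oxygen transfer may be slow and facial discrimination incomplete with the (Z)-trisubstituted allylic alcohol, which lowers the enantiomeric purity of everything that follows. The fallback separates the enantiomers with an enzyme; it sets out from 7 and comes back at 8. Hydroxyl-directed epoxidation of 7 with VO(acac)2 and t-BuOOH should give the racemic cis-epoxy alcohol F7. A lipase (a serine hydrolase, for example the lipase from Burkholderia cepacia) with vinyl acetate should acylate one enantiomer only, giving the acetate F8, drawn for the case that the (2R,3S)-alcohol reacts faster; the alcohol that remains is 8. If the preference is the reverse, the acetate of the (2S,3R) series is separated and methanolysed (K2CO3, MeOH) to 8.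

**Further compounds**

F1 | step 13 | trimethoxy{2-[(2S,3R)-2-methyl-3-[(3Z)-5-(TBDPS-oxy)-3-methylpent-3-en-1-yl]oxiran-2-yl]ethyl}silane | CO[Si](OC)(OC)CC[C@@]1(C)[C@@H](CC/C(C)=C\CO[Si](c2ccccc2)(c2ccccc2)C(C)(C)C)O1
F2 | step 13 | triethylammonium bis(benzene-1,2-diolato){2-[(2S,3R)-2-methyl-3-[(3Z)-5-(TBDPS-oxy)-3-methylpent-3-en-1-yl]oxiran-2-yl]ethyl}silicate | CC[NH+](CC)CC.C(C[C@@]1(C)[C@@H](CC/C(C)=C\CO[Si](c2ccccc2)(c2ccccc2)C(C)(C)C)O1)[Si-]12(Oc3ccccc3O1)Oc1ccccc1O2
F3 | step 12 | [(2S,3R)-2-methyl-3-[(3Z)-5-(TBDPS-oxy)-3-methylpent-3-en-1-yl]oxiran-2-yl]methyl trifluoromethanesulfonate | FC(F)(F)S(=O)(=O)OC[C@@]1(C)[C@@H](CC/C(C)=C\CO[Si](c2ccccc2)(c2ccccc2)C(C)(C)C)O1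
F4 | step 12 | 3-[(2S,3R)-2-methyl-3-[(3Z)-5-(TBDPS-oxy)-3-methylpent-3-en-1-yl]oxiran-2-yl]propanenitrile | N#CCC[C@@]1(C)[C@@H](CC/C(C)=C\CO[Si](c2ccccc2)(c2ccccc2)C(C)(C)C)O1
F5 | step 12 | 3-[(2S,3R)-2-methyl-3-[(3Z)-5-(TBDPS-oxy)-3-methylpent-3-en-1-yl]oxiran-2-yl]propanal | O=CCC[C@@]1(C)[C@@H](CC/C(C)=C\CO[Si](c2ccccc2)(c2ccccc2)C(C)(C)C)O1
F6 | step 12 | tert-butyl (5Z)-2-(diphenoxyphosphoryl)-7-(TBDPS-oxy)-6-methylhept-5-enoate (racemic) | C/C(=C/CCC(C(=O)OC(C)(C)C)P(=O)(Oc1ccccc1)Oc1ccccc1)CO[Si](c1ccccc1)(c1ccccc1)C(C)(C)C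
F7 | step 5 | racemic cis-[2-methyl-3-[(3Z)-5-(TBDPS-oxy)-3-methylpent-3-en-1-yl]oxiran-2-yl]methanol, (2S,3R) and (2R,3S) | OC[C@@]1(C)[C@@H](CC/C(C)=C\CO[Si](c2ccccc2)(c2ccccc2)C(C)(C)C)O1.OC[C@]1(C)[C@H](CC/C(C)=C\CO[Si](c2ccccc2)(c2ccccc2)C(C)(C)C)O1
F8 | step 5 | [(2R,3S)-2-methyl-3-[(3Z)-5-(TBDPS-oxy)-3-methylpent-3-en-1-yl]oxiran-2-yl]methyl acetate | CC(=O)OC[C@]1(C)[C@H](CC/C(C)=C\CO[Si](c2ccccc2)(c2ccccc2)C(C)(C)C)O1
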